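Once the feed has ended, every free monomer charged is free, sits in a chain, or has gone into self-condensation product, so these three shares add up to the whole charge, and the product can be read by difference; during the feed, part of the charge has not yet gone in, and the three shares fall short of it. A second count holds too: on the list of suspects, each initiator makes one living end and no step destroys one.

| flask | free monomer | initiator | remark | time |
|---|---|---|---|---|
| south-east | 0.24 M (fed, over 0.60 min) | 2.4 mM | run made earlier; the fed solution adds 0.50 times the starting volume |  |
| north | 0.24 M (fed, over 0.60 min) | 9.6 mM | run made earlier; the fed solution adds 0.50 times the starting volume |  |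
| summer | 0.24 M (fed, over 0.60 min) | 4.8 mM | the fed solution adds 0.50 times the starting volume | 5.0 min |
| autumn | 0.24 M (fed, over 1.2 min) | 4.8 mM | the fed solution adds 0.50 times the starting volume | 5.0 min |
| noon | 0.24 M (fed, over 2.5 min) | 4.8 mM | the fed solution adds 0.50 times the starting volume | 5.0 min |
| spring | 0.24 M (fed, over 5.0 min) | 4.8 mM | the fed solution adds 0.50 times the starting volume | 5.0 min |

| run | time / min | monomer in chains / % | free monomer / % |
|---|---|---|---|
| south-east | 0.200 | 0.5 | 30.1 |
| south-east | 0.667 | 4.4 | 58.3 |
| south-east | 1.00 | 7.3 | 37.7 |
| south-east | 1.50 | 9.0 | 23.9 |
| south-east | 2.50 | 11.9 | 13.1 |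
| south-east | 3.00 | 13.4 | 11.2 |
| north | 0.250 | 5.1 | 33.5 |
| north | 0.417 | 10.3 | 48.1 |
| north | 0.667 | 18.3 | 51.9 |
| north | 1.00 | 25.1 | 31.1 |
| north | 2.00 | 35.8 | 10.2 |
| north | 3.00 | 40.6 | 5.1 |

(readings scatter by 0.3 percentage points)

- a species is counted by the free monomer in it: one self-condensation product counts as two
- charges are per starting volume, the dose included; the dosed solution carries all of it
- on the list of suspects stand: free monomer + initiator -> living end + monomer in chains; free monomer + living end -> monomer in chains + living end; 2 free monomer -> self-condensation product
- percentages count the whole charge, also what has not yet gone in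
- "hardly changes" means that all values lie within two and a half points (for a concentration: within two and a half percent of the largest)

* [monomer in chains] at the end for summer, autumn, noon, spring, in this order
* how the row runs (falls, then rises / hardly changes / falls all the way / rises all the way / rises, then falls)

At a fixed number of living ends, chains grow first order in free monomer, which is pseudo-first-order, while self-condensation goes with its square. Let m be free monomer and U monomer in chains, both in percent of the charge. Then self-condensation takes m/m* times what chains take, a selectivity factor, where m* is the even level, the free monomer at which the two paths take equal amounts. It scales with the living ends. After the feed, falling from m_a to m_b gives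

ΔU = m* · ln[(m_a + m*)/(m_b + m*)]

I read m* from the north run between 1.00 min and 2.00 min. Chains gained 11 percentage points and the product took the rest of the 21 points that free monomer lost. Multiplying that ratio by the mean of m gave

m*(north) = 21.7%

The south-east run gave 6.79%, a factor 3.20 lower where the initiator is 4.00 times lower. Its chain gain was only 2.9 points, so I kept north and scaled it:

m* = 10.8% at 4.8 mM

For summer, I took geometric means of the two runs at 1.00 min, since 4.8 mM lies at that mean of their initiators: U = 13.5% and m = 34.2%. Using up that free monomer gave

U = 29.0%, or 0.0464 M

This is my figure for free monomer used up, not for 5.0 min, so it isn't the forecast's number.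

The forecast gave 0.043 M, 0.047 M, 0.058 M and 0.054 M, with the shape "rises, then falls", on the ground that “Slower dosing keeps free monomer low”.

The flasks gave 0.0427 M, 0.0458 M, 0.0502 M and 0.0483 M, so the row's shape was "rises, then falls", as forecast, with noon 0.00780 M under the forecast.

    free monomer + initiator → living end + monomer in chains (k = 2.80 M⁻¹ s⁻¹)
    free monomer + living end → monomer in chains + living end, rate k2*[living end]*[free monomer] (k = 1.50 M⁻¹ s⁻¹)
    2 free monomer → self-condensation product (k = 0.130 M⁻¹ s⁻¹)

In summer, self-condensation used free monomer 4.8 times as fast as chains did at 0.667 min, but 0.31 times as fast at 5.00 min, where the 3.60% still free over m* gives 0.333. In spring, 22.5% was still free at 5.00 min with 30.2% in chains, the rule adds 12 points, and the flask stood at 42.6% at 50.0 min.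

The readings were computed for substances that don't exist; noise was put on by code.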